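**Retrosynthetic overview**

1. The strategy rests on ring A: a fully substituted phloroglucinol ring in which the quaternary carbon on C6 sits between the C5 and C7 oxygens and C8 is the only ring C–H. That C5(O)–C6(CR3)–C7(O)–C8(H) sequence is what a vinylketene and a siloxyalkyne deliver.
2. Target ⇐ tris-silyl flavanone (global desilylation) ⇐ ring A cut at C8–C8a, C5–C6, C7–C8 and C4a–C5, giving a (2S)-2-aryl-6-(diazoacetyl)dihydropyran-4-one (ring C with ring B attached) and the triisopropylsilyl ynol ether that carries the quaternary carbon.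
3. Diazoketone ⇐ pyranone-6-carboxylic acid ⇐ methyl ester ⇐ catalytic asymmetric vinylogous aldol/cyclocondensation (formal hetero-Diels–Alder) of bis-silylated 3,4-dihydroxybenzaldehyde with the bis-silyl dienol ether of methyl 2,4-dioxopentanoate.
4. Ynol ether ⇐ ethyl 2,2-dimethylbut-3-enoate by ynolate homologation.
5. Ring order: ring B is bought, ring C is closed in step 3 with C2 set there, ring A is built last in step 7.

Key step: step 7

Remark on the chemistry: (S)-BINOL is assumed to direct the dienol ether to the Si face of the aryl aldehyde, the sense usual for BINOL–titanium additions to aryl aldehydes. The (2Z) enol ether geometry written for the silyl diene and its aldol adduct is arbitrary, since that double bond ends up inside ring C.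

**Step 1**
Reactants: 1 3,4-dihydroxybenzaldehyde
Product: 2 3,4-bis(triisopropylsilyloxy)benzaldehyde
Conditions: TIPSCl (2.5 equiv), imidazole (5 equiv), DMAP (cat.), DMF, 23 → 40 °C
Reagents that add atoms: triisopropylsilyl chloride, CC(C)[Si](Cl)(C(C)C)C(C)C
Why: Imidazole-promoted silylation of both phenols; aryl triisopropylsilyl ethers are chosen because they should withstand the Lewis acid, TFA, Me3SnOH, diazomethane and irradiation of the later steps and leave together with the ring A silyl ether at the end.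

**Step 2**
Reactants: 3 methyl 2,4-dioxopentanoate
Product: 4 methyl (2Z)-2,4-bis(trimethylsilyloxy)penta-2,4-dienoate
Conditions: TMSOTf (2.2 equiv), Et3N (2.6 equiv), Et2O, 0 → 23 °C
Reagents that add atoms: trimethylsilyl trifluoromethanesulfonate, C[Si](C)(C)OS(=O)(=O)C(F)(F)F
Why: Double soft enolisation with silyl triflate and amine, the known way from 1,3-diketones to 2,4-bis(silyloxy)-1,3-dienes, converts the enolised diketone and then its methyl terminus into the bis-silyl dienol ether, which is moisture-sensitive and is used directly after removal of the ammonium salt.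

**Step 3**
Reactants: 2 3,4-bis(triisopropylsilyloxy)benzaldehyde; 4 methyl (2Z)-2,4-bis(trimethylsilyloxy)penta-2,4-dienoate
Product: 6 methyl (2S)-2-[3,4-bis(triisopropylsilyloxy)phenyl]-4-oxo-3,4-dihydro-2H-pyran-6-carboxylate, via silylated aldol adduct 5 (not isolated)
Conditions: Ti(OiPr)4 (20 mol%), (S)-BINOL (20 mol%), 4 Å MS, THF, −78 → −20 °C; then TFA, CH2Cl2, 0 °C
Reagents that add atoms: none
Why: Catalytic enantioselective vinylogous Mukaiyama aldol addition (formal hetero-Diels–Alder reaction) of a 1,3-bis(silyloxy)diene to an aryl aldehyde under a BINOL–Ti(OiPr)4 Lewis acid, in which the terminal CH2 carbon of 4 attacks the Si face of 2 so that the chiral titanium complex sets C2 as (S), followed by TFA-induced desilylation and 6-endo addition–elimination of the carbinol oxygen at the silyloxy-bearing carbon, which closes ring C without touching the C2–O bond.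

**Step 4**
Reactants: 6 methyl (2S)-2-[3,4-bis(triisopropylsilyloxy)phenyl]-4-oxo-3,4-dihydro-2H-pyran-6-carboxylate
Product: 7 (2S)-2-[3,4-bis(triisopropylsilyloxy)phenyl]-4-oxo-3,4-dihydro-2H-pyran-6-carboxylic acid
Conditions: Me3SnOH (4 equiv), ClCH2CH2Cl, 70 °C; then 1 M HCl wash
Reagents that add atoms: trimethyltin hydroxide, C[Sn](C)(C)O
Why: Trimethyltin hydroxide cleaves methyl esters under near-neutral conditions, which avoids the hydroxide-induced β-elimination at O1–C2 that would open ring C and racemise C2, and it should leave the aryl silyl ethers alone.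

**Step 5**
Reactants: 7 (2S)-2-[3,4-bis(triisopropylsilyloxy)phenyl]-4-oxo-3,4-dihydro-2H-pyran-6-carboxylic acid
Product: 9 (2S)-2-[3,4-bis(triisopropylsilyloxy)phenyl]-6-(2-diazoacetyl)-2,3-dihydro-4H-pyran-4-one, via acid chloride 8 (not isolated)
Conditions: Me2C=C(Cl)NMe2 (1.2 equiv), CH2Cl2, 0 → 23 °C; then CH2N2 (3 equiv), Et2O, 0 °C
Reagents that add atoms: diazomethane, C=[N+]=[N-]
Why: Acylation of diazomethane by an acid chloride (first stage of the Arndt–Eistert sequence); the α-chloroenamine forms 8 without releasing HCl, and excess diazomethane at 0 °C for a short time takes up the HCl of the acylation before the electron-poor ring alkene can undergo dipolar cycloaddition.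

**Step 6**
Reactants: 10 ethyl 2,2-dimethylbut-3-enoate
Product: 13 triisopropyl[(3,3-dimethylpent-4-en-1-yn-1-yl)oxy]silane, via dibromoketone enolate 11 (not isolated), via lithium ynolate 12 (not isolated)
Conditions: CH2Br2, lithium 2,2,6,6-tetramethylpiperidide, THF, −78 °C; LiN(SiMe3)2, −78 → −20 °C; n-BuLi, −78 → 23 °C; TIPSCl, 0 → 23 °C
Reagents that add atoms: dibromomethane, BrCBr; triisopropylsilyl chloride, CC(C)[Si](Cl)(C(C)C)C(C)C
Why: Kowalski ynolate homologation: LiCHBr2 is acylated by 10 to give dibromoketone enolate 11, bromine–lithium exchange with n-BuLi triggers a 1,2-shift of the tert-alkyl group to ynolate 12, and the bulky silyl chloride reacts at oxygen to give the ynol ether.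

**Step 7**
Reactants: 9 (2S)-2-[3,4-bis(triisopropylsilyloxy)phenyl]-6-(2-diazoacetyl)-2,3-dihydro-4H-pyran-4-one; 13 triisopropyl[(3,3-dimethylpent-4-en-1-yn-1-yl)oxy]silane
Product: 18 (2S)-2-[3,4-bis(triisopropylsilyloxy)phenyl]-5-hydroxy-6-(2-methylbut-3-en-2-yl)-7-(triisopropylsilyloxy)chroman-4-one, via vinylketene 14 (not isolated), via vinylcyclobutenone 15 (not isolated), via dienylketene 16 (not isolated), via cyclohexadienone tautomer 17 (not isolated)
Conditions: 13 (1.5 equiv), hν (medium-pressure Hg lamp, Pyrex, λ > 300 nm), degassed ClCH2CH2Cl, 23 °C; then 80 °C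
Reagents that add atoms: none
Why: Light expels N2 from 9 and the pyranyl carbon (the later C8a) shifts to the former diazo carbon (Wolff rearrangement, forming C8–C8a) to give vinylketene 14, whose carbonyl carbon becomes C5; the polarised ynol ether 13 then adds in a [2+2] sense (C5–C6 and C7–C8) to give 4-vinylcyclobutenone 15. Heating opens 15 by reversible 4π electrocyclic cleavage to dienylketene 16, and ring A closes by thermal disrotatory 6π electrocyclisation of the C5 ketene carbon onto C4a, after which the C4a hydrogen of dienone 17, α to the C4 ketone, tautomerises to give the C5 phenol. The closest known reaction type is the benzannulation of α,β-unsaturated α′-diazoketones with triisopropylsiloxyalkynes (Danheiser benzannulation, photochemical Wolff variant), known for cycloalkenyl, aryl and heteroaryl diazoketones. No stereocentre is created, and C2 is remote from every bond change, so its (S) configuration should be carried through. The selectivity needed is regiochemical: the nucleophilic alkyne carbon, the one bearing the tert-alkyl group, must bond to the ketene carbonyl carbon, which the silyloxy donor on the other alkyne carbon secures, so the quaternary substituent lands on C6 between the C5 hydroxyl and the C7 silyl ether. The side-chain vinyl group is insulated from the alkyne by the quaternary carbon and is far less reactive toward the ketene than the ynol ether.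

**Step 8**
Reactants: 18 (2S)-2-[3,4-bis(triisopropylsilyloxy)phenyl]-5-hydroxy-6-(2-methylbut-3-en-2-yl)-7-(triisopropylsilyloxy)chroman-4-one
Product: 19 (2S)-2-(3,4-dihydroxyphenyl)-5,7-dihydroxy-6-(2-methylbut-3-en-2-yl)-2,3-dihydro-4H-chromen-4-one
Conditions: Bu4NF (3.5 equiv), AcOH (4 equiv), THF, 0 → 23 °C, argon
Reagents that add atoms: none
Why: Fluoride-induced cleavage of the three aryl silyl ethers, buffered with acetic acid so that no phenoxide or C3 enolate builds up that could open ring C to the chalcone and racemise C2 or let the catechol oxidise; the 1,1-dimethylallyl group and the hydrogen-bonded C5 hydroxyl are untouched.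

**Compound list**

1 | 3,4-dihydroxybenzaldehyde | O=Cc1ccc(O)c(O)c1 | starting material
2 | 3,4-bis(triisopropylsilyloxy)benzaldehyde | O=Cc1ccc(O[Si](C(C)C)(C(C)C)C(C)C)c(O[Si](C(C)C)(C(C)C)C(C)C)c1 | intermediate
3 | methyl 2,4-dioxopentanoate | COC(=O)C(=O)CC(C)=O | starting material
4 | methyl (2Z)-2,4-bis(trimethylsilyloxy)penta-2,4-dienoate | COC(=O)/C(O[Si](C)(C)C)=C/C(O[Si](C)(C)C)=C | intermediate
5 | methyl (2Z,6S)-6-[3,4-bis(triisopropylsilyloxy)phenyl]-4-oxo-2,6-bis(trimethylsilyloxy)hex-2-enoate (silylated aldol adduct, not isolated) | COC(=O)/C(O[Si](C)(C)C)=C/C(=O)C[C@H](O[Si](C)(C)C)c1ccc(O[Si](C(C)C)(C(C)C)C(C)C)c(O[Si](C(C)C)(C(C)C)C(C)C)c1 | intermediate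
6 | methyl (2S)-2-[3,4-bis(triisopropylsilyloxy)phenyl]-4-oxo-3,4-dihydro-2H-pyran-6-carboxylate | COC(=O)C1=CC(=O)C[C@@H](c2ccc(O[Si](C(C)C)(C(C)C)C(C)C)c(O[Si](C(C)C)(C(C)C)C(C)C)c2)O1 | intermediate
7 | (2S)-2-[3,4-bis(triisopropylsilyloxy)phenyl]-4-oxo-3,4-dihydro-2H-pyran-6-carboxylic acid | OC(=O)C1=CC(=O)C[C@@H](c2ccc(O[Si](C(C)C)(C(C)C)C(C)C)c(O[Si](C(C)C)(C(C)C)C(C)C)c2)O1 | intermediate
8 | (2S)-2-[3,4-bis(triisopropylsilyloxy)phenyl]-4-oxo-3,4-dihydro-2H-pyran-6-carbonyl chloride (not isolated) | ClC(=O)C1=CC(=O)C[C@@H](c2ccc(O[Si](C(C)C)(C(C)C)C(C)C)c(O[Si](C(C)C)(C(C)C)C(C)C)c2)O1 | intermediate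
9 | (2S)-2-[3,4-bis(triisopropylsilyloxy)phenyl]-6-(2-diazoacetyl)-2,3-dihydro-4H-pyran-4-one | [N-]=[N+]=CC(=O)C1=CC(=O)C[C@@H](c2ccc(O[Si](C(C)C)(C(C)C)C(C)C)c(O[Si](C(C)C)(C(C)C)C(C)C)c2)O1 | intermediate
10 | ethyl 2,2-dimethylbut-3-enoate | C=CC(C)(C)C(=O)OCC | starting material
11 | lithium 1,1-dibromo-3,3-dimethylpenta-1,4-dien-2-olate (not isolated) | [Li+].[O-]C(=C(Br)Br)C(C)(C)C=C | intermediate
12 | lithium 3,3-dimethylpent-4-en-1-yn-1-olate (not isolated) | [Li+].[O-]C#CC(C)(C)C=C | intermediate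
13 | triisopropyl[(3,3-dimethylpent-4-en-1-yn-1-yl)oxy]silane | C=CC(C)(C)C#CO[Si](C(C)C)(C(C)C)C(C)C | intermediate
14 | (2S)-2-[3,4-bis(triisopropylsilyloxy)phenyl]-6-(2-oxoethenyl)-2,3-dihydro-4H-pyran-4-one (vinylketene, not isolated) | O=C=CC1=CC(=O)C[C@@H](c2ccc(O[Si](C(C)C)(C(C)C)C(C)C)c(O[Si](C(C)C)(C(C)C)C(C)C)c2)O1 | intermediate
15 | 4-[(2S)-2-[3,4-bis(triisopropylsilyloxy)phenyl]-4-oxo-3,4-dihydro-2H-pyran-6-yl]-2-(2-methylbut-3-en-2-yl)-3-(triisopropylsilyloxy)cyclobut-2-en-1-one (both epimers at the cyclobutenone sp3 carbon, not isolated) | O=C1C(C(C)(C)C=C)=C(O[Si](C(C)C)(C(C)C)C(C)C)C1C2=CC(=O)C[C@@H](c3ccc(O[Si](C(C)C)(C(C)C)C(C)C)c(O[Si](C(C)C)(C(C)C)C(C)C)c3)O2 | intermediate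
16 | (2S)-2-[3,4-bis(triisopropylsilyloxy)phenyl]-6-[(1E)-4,4-dimethyl-3-(oxomethylidene)-2-(triisopropylsilyloxy)hexa-1,5-dien-1-yl]-2,3-dihydro-4H-pyran-4-one (dienylketene, not isolated) | O=C=C(C(C)(C)C=C)/C(O[Si](C(C)C)(C(C)C)C(C)C)=C\C1=CC(=O)C[C@@H](c2ccc(O[Si](C(C)C)(C(C)C)C(C)C)c(O[Si](C(C)C)(C(C)C)C(C)C)c2)O1 | intermediate
17 | (2S)-2-[3,4-bis(triisopropylsilyloxy)phenyl]-6-(2-methylbut-3-en-2-yl)-7-(triisopropylsilyloxy)-2,3-dihydro-4H-chromene-4,5(4aH)-dione (keto tautomer of 18, both C4a epimers, not isolated) | O=C1C(C(C)(C)C=C)=C(O[Si](C(C)C)(C(C)C)C(C)C)C=C2O[C@H](c3ccc(O[Si](C(C)C)(C(C)C)C(C)C)c(O[Si](C(C)C)(C(C)C)C(C)C)c3)CC(=O)C12 | intermediate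
18 | (2S)-2-[3,4-bis(triisopropylsilyloxy)phenyl]-5-hydroxy-6-(2-methylbut-3-en-2-yl)-7-(triisopropylsilyloxy)chroman-4-one | C=CC(C)(C)c1c(O[Si](C(C)C)(C(C)C)C(C)C)cc2c(c1O)C(=O)C[C@@H](c1ccc(O[Si](C(C)C)(C(C)C)C(C)C)c(O[Si](C(C)C)(C(C)C)C(C)C)c1)O2 | intermediate
19 | (2S)-2-(3,4-dihydroxyphenyl)-5,7-dihydroxy-6-(2-methylbut-3-en-2-yl)-2,3-dihydro-4H-chromen-4-one | C=CC(C)(C)c1c(O)cc2c(c1O)C(=O)C[C@@H](c1ccc(O)c(O)c1)O2 | target

**Step count**

Total step count: 8. Longest linear sequence: 6 steps (steps 1, 3, 4, 5, 7 and 8, from 1).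

**Steps most likely to fail**

Step 7 (benzannulation). The dihydropyranone enone and the product chromanone absorb in the same region as the diazoketone, so enone photocycloaddition to the alkyne or alkene of 13 and inner filtering may outrun ketene formation. Capture of the ketene by the hindered alkyne carbon may also be slow enough for ketene self-condensation or acylation of the product phenol to take over. The fallback generates the same ketene in the dark and sets out from 9. PhCO2Ag (cat.) and Et3N in THF–H2O should effect a thermal Wolff rearrangement with hydration to 2-[(2S)-2-[3,4-bis(triisopropylsilyloxy)phenyl]-4-oxo-3,4-dihydro-2H-pyran-6-yl]acetic acid F1. Me2C=C(Cl)NMe2 in CH2Cl2 converts it into 2-[(2S)-2-[3,4-bis(triisopropylsilyloxy)phenyl]-4-oxo-3,4-dihydro-2H-pyran-6-yl]acetyl chloride F2. F2 is added slowly to Et3N and 13 in toluene at 80 °C; dehydrochlorination gives vinylketene 14, and the known ketene–siloxyalkyne [2+2] addition and thermal 4-vinylcyclobutenone-to-phenol rearrangement lead through 15, 16 and 17 back to the route at 18.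

Step 3 (asymmetric aldol/cyclisation). The ester-bearing dienol ether is a weak nucleophile and the aldehyde is electron-rich, so a slow catalysed path may let a silyl-transfer background reaction erode the enantioselectivity. Benzylic ionisation under TFA may also cause dehydration or loss of configuration. The fallback builds the same ring stepwise from 2. A chiral bisphosphoramide/SiCl4-catalysed Mukaiyama aldol addition of 2-(trimethylsilyloxy)propene (catalyst antipode chosen for Si-face attack, CH2Cl2, −78 °C) should give (4S)-4-[3,4-bis(triisopropylsilyloxy)phenyl]-4-hydroxybutan-2-one F3. Et3SiOTf and 2,6-lutidine give (4S)-4-[3,4-bis(triisopropylsilyloxy)phenyl]-4-(triethylsilyloxy)butan-2-one F4. Kinetic deprotonation of the methyl group with LiN(SiMe3)2 (THF, −78 °C) and Claisen acylation with dimethyl oxalate give methyl (6S)-6-[3,4-bis(triisopropylsilyloxy)phenyl]-2,4-dioxo-6-(triethylsilyloxy)hexanoate F5. TFA in CH2Cl2 at 0 °C removes the triethylsilyl group and cyclodehydrates F5, which comes back to the route at 6.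

Step 6 (ynolate homologation). Acylation of LiCHBr2 by the α-quaternary ester may be slow, and the 1,2-shift of the tert-alkyl group may be incomplete, leaving dibromoketone-derived material. The fallback makes the ynolate by oxidation of an acetylide and sets out from 10. i-Bu2AlH (CH2Cl2, −78 °C) gives 2,2-dimethylbut-3-enal F6. The Ohira–Bestmann reagent (dimethyl (1-diazo-2-oxopropyl)phosphonate, K2CO3, MeOH) gives 3,3-dimethylpent-4-en-1-yne F7, a volatile alkyne that is carried on as a solution. n-BuLi (THF, −78 °C) followed by LiOOt-Bu (from t-BuOOH and LiN(SiMe3)2) oxidises the lithium acetylide to ynolate 12, which is silylated with TIPSOTf and so comes back to the route at 13.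

**Further compounds**

F1 | step 7 | 2-[(2S)-2-[3,4-bis(triisopropylsilyloxy)phenyl]-4-oxo-3,4-dihydro-2H-pyran-6-yl]acetic acid | OC(=O)CC1=CC(=O)C[C@@H](c2ccc(O[Si](C(C)C)(C(C)C)C(C)C)c(O[Si](C(C)C)(C(C)C)C(C)C)c2)O1
F2 | step 7 | 2-[(2S)-2-[3,4-bis(triisopropylsilyloxy)phenyl]-4-oxo-3,4-dihydro-2H-pyran-6-yl]acetyl chloride | ClC(=O)CC1=CC(=O)C[C@@H](c2ccc(O[Si](C(C)C)(C(C)C)C(C)C)c(O[Si](C(C)C)(C(C)C)C(C)C)c2)O1
F3 | step 3 | (4S)-4-[3,4-bis(triisopropylsilyloxy)phenyl]-4-hydroxybutan-2-one | CC(=O)C[C@H](O)c1ccc(O[Si](C(C)C)(C(C)C)C(C)C)c(O[Si](C(C)C)(C(C)C)C(C)C)c1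
F4 | step 3 | (4S)-4-[3,4-bis(triisopropylsilyloxy)phenyl]-4-(triethylsilyloxy)butan-2-one | CC(=O)C[C@H](O[Si](CC)(CC)CC)c1ccc(O[Si](C(C)C)(C(C)C)C(C)C)c(O[Si](C(C)C)(C(C)C)C(C)C)c1
F5 | step 3 | methyl (6S)-6-[3,4-bis(triisopropylsilyloxy)phenyl]-2,4-dioxo-6-(triethylsilyloxy)hexanoate | COC(=O)C(=O)CC(=O)C[C@H](O[Si](CC)(CC)CC)c1ccc(O[Si](C(C)C)(C(C)C)C(C)C)c(O[Si](C(C)C)(C(C)C)C(C)C)c1
F6 | step 6 | 2,2-dimethylbut-3-enal | C=CC(C)(C)C=O
F7 | step 6 | 3,3-dimethylpent-4-en-1-yne | C=CC(C)(C)C#C
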